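The trap in the flask below is to carry its start rate through to the asked time.

| flask | Q | D | remark | time |
|---|---|---|---|---|
| north-west | 1.1 M | 2 M | run made earlier |  |
| north | 2.2 M | 1.43 M | run made earlier |  |
| flask | 1.1 M | 1.43 M |  | 25 h |

| run | time / h | Q / % | L / % |
|---|---|---|---|
| north-west | 1.33 | 59.7 | 28.9 |
| north-west | 4.00 | 28.4 | 32.9 |
| north-west | 8.00 | 14.4 | 28.0 |
| north-west | 10.0 | 10.9 | 25.6 |
| north-west | 15.0 | 6.1 | 22.0 |
| north-west | 20.0 | 3.8 | 20.4 |
| north-west | 25.0 | 3.5 | 18.2 |
| north | 5.00 | 51.8 | 27.1 |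
| north | 10.0 | 46.5 | 25.3 |
| north | 15.0 | 46.1 | 25.2 |
| north | 20.0 | 45.9 | 25.6 |
| north | 25.0 | 45.7 | 25.2 |

(readings scatter by 0.5 percentage points)

- Q at 25 h, in percent of the Q charged
- L at 25 h, in percent of the Q charged
- X at 25 h, in percent of the Q charged
- Z at 25 h, in percent of the Q charged

- the earlier runs were read with a standard deviation of 0.5 percentage points

I reckon the rate alone. In the north-west run Q falls to 59.7 % by 1.33 h, while D averages about 88.9 % of its charge. Scaled to the D of the flask, that gives 0.312 h⁻¹, my start clock: the fraction of the Q present that goes per hour while D stands at its full charge, a pseudo-first-order constant. Its half-life, 2.22 h, is short against 25 h.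

Two factors slow the clock: q, the fraction of Q left, and d, the fraction of D left. The north run stalls at Q 45.7 %, which I read as D exhausted, its charge being 65.0 % of the Q charged, so each Q spent cost 1.20 D. The flask charges 1.30 D per Q, so d follows q closely and the rate falls roughly as q squared. Accumulated, as in a balanced step growth, one over q equals one plus clock times time. With 7.80 for that product, q comes to 11.4 %. Going round once more, that q leaves d at 18.4 %, so the rate at the asked time is about 2.10 % of the start rate, and I stay with my q.

The forecast says Q 16 %, L 31 %, X 16 % and Z 37 %: “Stepping through by hand, D falls to about 0.1 M by 25 h and Q reaches about 15%”. Its Q stands above mine.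

The flask gives Q 13.3 %, L 28.0 %, X 5.27 % and Z 36.4 %.

    D + L → Z + G (k = 4.06 × 10⁻⁵ L mol⁻¹ s⁻¹)
    L ⇌ J (K = 0.600, k = 4.03 × 10⁻⁵ s⁻¹)
    D + X → Z + G (k = 1.81 × 10⁻⁵ L mol⁻¹ s⁻¹)
    E ⇌ G, rate k4*(cs4 - [G]) while solid is left; crystals form when [G] > cs4 (solubility = 0.120 M, k = 0.00707 s⁻¹)
    Q + D → X + G (k = 5.59 × 10⁻⁶ L mol⁻¹ s⁻¹)
    Q + D → L + G (k = 5.83 × 10⁻⁵ L mol⁻¹ s⁻¹)

In the flask Q goes to L 10 times as fast as to X, at the start and at the asked time alike, and here the forecast parts from it, with X at 5.27 % against 16 %. In the flask at 25.0 h, with D down to 5.2 % of its charge, q times d stands at 0.692 %, and my clock, slowed by d, runs at 0.0162 h⁻¹. In a neighbouring flask, the same recipe but with 0.44 M of Q, D stands after the same time at 46 % of its charge and Q at 0.743 %, which on the same clock means a mean d of 62.9 %.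

The data stem from a simulated flask for substances that don't exist; noise was put on by code.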